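Readings and results come from a simulation with constants of no real substance, noise included.

The side product takes up one free monomer and one monomer in chains, so each act of that step leaves their difference unchanged. I call this difference the margin, D, monomer in chains minus free monomer, both in percent of the charge. Chain growth moves D. When growth has died and D is positive, free monomer is the limiting reagent of the side step, D is what remains in chains, and the rest of the charge is side product.

| setting | green | red | flask |
|---|---|---|---|
| free monomer | 0.43 M (fed, over 80 min) | 0.43 M (fed, over 80 min) | 0.43 M (fed, over 80 min) |
| transfer agent | 0.0129 M | 0.019 M | 0.0129 M |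
| initiator | 1.2 mM | 1.2 mM | 1.2 mM |
| remark | the very flask that is asked about, followed so far; the fed solution adds 1.0 times the starting volume | run made earlier; the fed solution adds 1.0 times the starting volume | the fed solution adds 1.0 times the starting volume |
| time |  |  | 15 d |

green run (percent of the free monomer charged)

| time / h | free monomer / % | monomer in chains / % | side product / % |
|---|---|---|---|
| 4.00 | 86.6 | 9.5 | 3.2 |
| 8.00 | 60.9 | 24.8 | 14.2 |
| 12.0 | 41.6 | 32.9 | 26.2 |
| 15.0 | 32.4 | 34.0 | 33.6 |
| 20.0 | 20.7 | 36.9 | 43.0 |
| 25.0 | 14.0 | 36.5 | 50.1 |
| 30.0 | 9.5 | 35.7 | 54.4 |

red run (percent of the free monomer charged)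

| time / d | free monomer / % | monomer in chains / % | side product / % |
|---|---|---|---|
| 0.333 | 63.6 | 23.5 | 12.6 |
| 0.833 | 26.3 | 30.8 | 43.1 |
| 1.67 | 10.6 | 26.4 | 63.5 |
| 2.50 | 5.8 | 22.3 | 71.0 |
| 4.00 | 2.8 | 18.4 | 78.8 |
| 5.00 | 3.0 | 17.7 | 80.1 |
| 6.00 | 1.2 | 17.4 | 81.2 |

(readings scatter by 0.5 percentage points)

- percent here means free monomer units held: one side product counts as two
- what is said of monomer in chains includes idle complex
- amounts are per litre of the starting volume; all of the dose is in the solution fed
- steps under discussion: free monomer + initiator -> living end + monomer in chains; free monomer + living end -> monomer in chains + living end; living end + transfer agent -> dead chain; initiator -> spent initiator; free monomer + monomer in chains -> side product; initiator + monomer in chains <-> idle complex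
- the reaction counts as stopped when no species that holds the free monomer changes by six tenths of a point or more over the second half of the time

* why nothing more happens at 15 d, or that something still does (it is still moving / no working catalyst is left / all of the free monomer has reacted / forward and back rates have come level)
* part of the free monomer gone at 15 d
* the monomer in chains standing at 15 d, as a percentage of the free monomer charged
* the side product standing at 15 d, as a percentage of the free monomer charged

So where does D stop in the green flask? At 30.0 h it reads 26 percentage points. Over the last readings, its rise shrinks by a factor of 0.478 per step, and summing that series gives 30 points.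

Does free monomer clear in time? With D fixed, the rate κ·M·(M+D) integrates to a ratio of free monomer to chains that falls as exp(−κDt). In the red run this ratio falls at 0.416 d⁻¹, at a margin of 16 points, so I read κ as 2.67 d⁻¹ per whole charge. The green flask then clears at 0.790 d⁻¹, a half-time of 0.877 d, which is short against 15 d. I therefore expect 29.6% in chains and the rest of the charge as side product.

The forecast says all of the free monomer has reacted, with 100% gone, 28% in chains and 72% as side product, since “chains remain in excess”; its chains figure lies below my margin.

The flask gives all of the free monomer has reacted, with >99.9% gone, 29.7% in chains and 70.3% as side product, so the margin and the chains agree. Growth took 64.6% of the charge and the side step 35.2%, a difference of 29 points, and the side step's half-life of free monomer at 0.342 d, 1.1 d, is short against 15 d.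

    free monomer + initiator → living end + monomer in chains (k = 0.0160 M⁻¹ min⁻¹)
    free monomer + living end → monomer in chains + living end, rate k2*[living end]*[free monomer] (k = 4.00 M⁻¹ min⁻¹)
    living end + transfer agent → dead chain (kL = 0.180 M⁻¹ min⁻¹)
    initiator → spent initiator (k = 3.40 × 10⁻⁴ min⁻¹)
    free monomer + monomer in chains → side product (k = 0.00810 M⁻¹ min⁻¹)
    initiator + monomer in chains ⇌ idle complex (K = 1.50 M⁻¹, k = 0.0100 M⁻¹ min⁻¹)

With 1.7 M of free monomer, κ grows with the charge, so a margin like this flask's clears at 3.12 d⁻¹. That neighbour ends with 0% free monomer, 14.6% in chains and 85.4% as side product.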